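A direct plan would build the seven-membered ring B first and annulate the five-membered ring A onto it.
2,5-Dimethylanisole would be Birch-reduced and ring-expanded with dibromocarbene to 3,6-dimethylcyclohepta-2,5-dien-1-one A1.
A ketone homoenolate from 1-isopropylcyclopropan-1-ol A2 would add to A1 under a chiral copper catalyst, the enolate would close by aldol to ketol A3, and reduction to jaeschkeanadiol A4 and acylation would finish.
Weakest would be the asymmetric conjugate addition that creates quaternary C1: a homoenolate on a β,β-disubstituted dienone would rest on catalyst control alone, without close precedent.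
The aldol ring closure would set C4 and C5 only through a reversible equilibration toward the trans-fused ketol.
The carbene ring expansion with debromination would add steps without adding complexity and would give a skipped dienone prone to conjugation.

**Strategy.** In ring A the oxygen-bearing C6 hangs on C5 next to quaternary C1, so C1=C5–C6–O is an allyl carbinol array. Cutting C1–C10 by an anionic oxy-Cope shift and C8=C9 by metathesis exposes (S)-terpinen-4-ol: its ten carbons are C1–C6, the C1 methyl and the isopropyl group, and its carbinol is C4. After ring contraction the formyl carbon C6 is used twice: a reagent-set C6 allyl carbinol hands its configuration suprafacially to C1 and regenerates the aldehyde, which then takes the methallyl arm. One operation fixes C1 and C5 relative to the bought C4. No asymmetric conjugate addition, aldol equilibration or ring expansion remains, and the bicycle appears only in the last step.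

Key step: step 5

Assumption: enantiopure (S)-(+)-terpinen-4-ol is taken as commercially available; atoms carry daucane numbers (C1 quaternary, C4 carbinol, C5 ring-fusion CH, C6 ester carbon, C8=C9 alkene).

Step 1
Reactants: 1 (S)-(+)-terpinen-4-ol
Product: 2 (S)-triethyl{[4-methyl-1-(propan-2-yl)cyclohex-3-en-1-yl]oxy}silane
Conditions: TESOTf, 2,6-lutidine, CH2Cl2, −78 → 0 °C
Reagents that add atoms: triethylsilyl triflate CC[Si](CC)(CC)OS(=O)(=O)C(F)(F)F
Why: Silylation of the hindered tertiary alcohol with a silyl triflate masks the hydroxyl, which after ring cleavage would form a hemiketal or open by retro-aldol; the carbinol stereocentre (C4 of the target) is not touched.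

Step 2
Reactants: 2 (S)-triethyl{[4-methyl-1-(propan-2-yl)cyclohex-3-en-1-yl]oxy}silane
Product: 4 (S)-3-isopropyl-6-oxo-3-(triethylsilyloxy)heptanal, via secondary ozonide 3 (not isolated)
Conditions: O3, CH2Cl2, −78 °C; then PPh3, −78 → 25 °C
Reagents that add atoms: ozone [O-][O+]=O
Why: Ozonolysis with reductive work-up cleaves the only C=C bond to the 1,6-keto aldehyde that holds C1 to C6; the silyl ether and the stereocentre are inert.

Step 3
Reactants: 4 (S)-3-isopropyl-6-oxo-3-(triethylsilyloxy)heptanal
Product: 5 (R)-5-isopropyl-2-methyl-5-(triethylsilyloxy)cyclopent-1-ene-1-carbaldehyde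
Conditions: piperidine (0.3 equiv), AcOH (0.3 equiv), PhMe, 25 → 60 °C
Reagents that add atoms: none
Why: Amine-catalysed intramolecular aldol condensation, in which the aldehyde enamine (C5) attacks the methyl ketone (C1) in a five-membered closure helped by quaternary C4 and the free tertiary aldol hydroxyl is lost toward conjugation, expected to be faster than loss of the β-silyloxy group; C4 is not touched.

Step 4
Reactants: 5 (R)-5-isopropyl-2-methyl-5-(triethylsilyloxy)cyclopent-1-ene-1-carbaldehyde
Product: 7 (S)-1-[(R)-5-isopropyl-2-methyl-5-(triethylsilyloxy)cyclopent-1-en-1-yl]but-3-en-1-ol, via diisopinocampheylborinate ester 6 (not isolated)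
Conditions: (−)-Ipc2BOMe (from (+)-α-pinene), allylMgBr, Et2O, −78 → 25 °C; then 5, −78 °C; then NaOH, H2O2, 0 → 25 °C
Reagents that add atoms: allylmagnesium bromide C=CC[Mg]Br
Why: Brown allylboration through a closed chair transition state, in which this reagent antipode (the one that adds to the si face of aldehydes) sets the temporary C6 carbinol as S under reagent control, with 1,2-addition only.

Step 5
Reactants: 7 (S)-1-[(R)-5-isopropyl-2-methyl-5-(triethylsilyloxy)cyclopent-1-en-1-yl]but-3-en-1-ol
Product: 9 (1R,2R,5R)-2-allyl-5-isopropyl-2-methyl-5-(triethylsilyloxy)cyclopentane-1-carbaldehyde, via potassium enolate 8 (not isolated)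
Conditions: KH, 18-crown-6, THF, 0 → 25 °C; then AcOH, −78 °C; then Et3N, CH2Cl2, 25 °C (equilibration at C5)
Reagents that add atoms: none
Why: Anionic oxy-Cope rearrangement, in which the potassium alkoxide of the 3-oxy-1,5-diene C1=C5–C6(O–)–CH2–CH=CH2 undergoes a charge-accelerated [3,3] shift through a chair transition state that breaks C6–CH2 and forms C1–C10 to give aldehyde enolate 8. The closest known reaction type is the crown-ether-promoted oxy-Cope rearrangement of secondary 1-cycloalkenyl homoallyl carbinols, including cases that form quaternary carbons. The step closes no ring; it installs on C1 the allyl arm whose metathesis closes ring B in step 10. C1 is set by suprafacial transfer from C6: with C6–H eclipsing the C1 methyl group (1,3-allylic strain) and the alkoxide turned toward C4, the allyl group of the 6S carbinol lies on the isopropyl face, so C10 ends up cis to isopropyl and trans to the C4 oxygen, the face that an intermolecular cuprate addition to 5 would be expected to avoid. C5 is set afterwards by protonation and amine equilibration, which should place the formyl group trans to isopropyl and allyl. The step needs the [3,3] shift to outrun fragmentation to allylpotassium and β-elimination of the silyloxy group from 8, which the naked alkoxide at 0 to 25 °C and the cold acidic quench are meant to secure.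

Step 6
Reactants: 9 (1R,2R,5R)-2-allyl-5-isopropyl-2-methyl-5-(triethylsilyloxy)cyclopentane-1-carbaldehyde
Product: 11 (S)-1-[(1S,2R,5R)-2-allyl-5-isopropyl-2-methyl-5-(triethylsilyloxy)cyclopentyl]-3-methylbut-3-en-1-ol, via diisopinocampheylborinate ester 10 (not isolated)
Conditions: (−)-Ipc2BOMe, 2-methylallylmagnesium chloride, Et2O, −78 → 25 °C; then 9, −78 → −40 °C; then NaOH, H2O2, 0 → 25 °C
Reagents that add atoms: 2-methylallylmagnesium chloride C=C(C)C[Mg]Cl
Why: Brown 2-methylallylboration under neutral conditions, in which the same reagent antipode adds to the si face of the hindered aldehyde through a chair transition state and sets C6 as S, while the epimerisable C5 and the β-silyloxy group see no base.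

Step 7
Reactants: 12 vanillic acid
Product: 14 4-(tert-butyldimethylsilyloxy)-3-methoxybenzoic acid, via bis-silylated silyl ester 13 (not isolated)
Conditions: TBSCl (2.5 equiv), imidazole, DMF, 25 °C; then AcOH–THF–H2O (3:1:1), 25 °C
Reagents that add atoms: tert-butyldimethylsilyl chloride CC(C)(C)[Si](C)(C)Cl
Why: Silylation of phenol and acid followed by selective hydrolysis of the labile silyl ester leaves the phenol as a silyl ether that falls together with the triethylsilyl group in step 9; no stereocentre.

Step 8
Reactants: 11 (S)-1-[(1S,2R,5R)-2-allyl-5-isopropyl-2-methyl-5-(triethylsilyloxy)cyclopentyl]-3-methylbut-3-en-1-ol; 14 4-(tert-butyldimethylsilyloxy)-3-methoxybenzoic acid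
Product: 15 (S)-1-[(1S,2R,5R)-2-allyl-5-isopropyl-2-methyl-5-(triethylsilyloxy)cyclopentyl]-3-methylbut-3-en-1-yl 4-(tert-butyldimethylsilyloxy)-3-methoxybenzoate
Conditions: DCC, DMAP (1 equiv), CH2Cl2, 0 → 40 °C
Reagents that add atoms: none
Why: Steglich esterification of the only free hydroxyl (secondary C6–OH) by carbodiimide activation and acyl transfer through DMAP; the C6–O bond is not broken, so no stereocentre is touched.

Step 9
Reactants: 15 (S)-1-[(1S,2R,5R)-2-allyl-5-isopropyl-2-methyl-5-(triethylsilyloxy)cyclopentyl]-3-methylbut-3-en-1-yl 4-(tert-butyldimethylsilyloxy)-3-methoxybenzoate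
Product: 16 (S)-1-[(1S,2R,5R)-2-allyl-5-hydroxy-5-isopropyl-2-methylcyclopentyl]-3-methylbut-3-en-1-yl 4-hydroxy-3-methoxybenzoate
Conditions: HF·pyridine, pyridine, THF, 0 → 25 °C
Reagents that add atoms: none
Why: Fluoride-mediated desilylation removes the aryl silyl ether and the tertiary triethylsilyl ether in one buffered operation that leaves the benzoate and both alkenes intact; no stereocentre is touched.

Step 10
Reactants: 16 (S)-1-[(1S,2R,5R)-2-allyl-5-hydroxy-5-isopropyl-2-methylcyclopentyl]-3-methylbut-3-en-1-yl 4-hydroxy-3-methoxybenzoate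
Product: 17 teferin
Conditions: second-generation Hoveyda–Grubbs catalyst RuCl2(H2IMes)(=CH–C6H4–2-OiPr) (5 mol%), PhMe (0.005 M), 80 °C
Reagents that add atoms: none
Why: Ring-closing metathesis of the allyl arm on C1 with the 2-methylallyl arm on C6 closes ring B at C8=C9 as the trisubstituted ring alkene with loss of ethylene; the arms are trans on ring A and should give the trans-fused bicycle, and the ruthenium carbene tolerates the free phenol and tertiary hydroxyl.

**Compound list**

1 | (S)-(+)-terpinen-4-ol, (S)-4-methyl-1-(propan-2-yl)cyclohex-3-en-1-ol | CC1=CC[C@](O)(C(C)C)CC1 | starting material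
2 | (S)-triethyl{[4-methyl-1-(propan-2-yl)cyclohex-3-en-1-yl]oxy}silane | CC1=CC[C@](O[Si](CC)(CC)CC)(C(C)C)CC1 | intermediate
3 | secondary ozonide of 2 (1,2,4-trioxolane across the former C=C bond) | CC12CC[C@@](O[Si](CC)(CC)CC)(C(C)C)CC(O1)OO2 | intermediate
4 | (S)-3-isopropyl-6-oxo-3-(triethylsilyloxy)heptanal | O=CC[C@](O[Si](CC)(CC)CC)(C(C)C)CCC(C)=O | intermediate
5 | (R)-5-isopropyl-2-methyl-5-(triethylsilyloxy)cyclopent-1-ene-1-carbaldehyde | O=CC1=C(C)CC[C@@]1(O[Si](CC)(CC)CC)C(C)C | intermediate
6 | diisopinocampheylborinate ester of 7 | C=CC[C@H](OB([C@@H]3C[C@@H]4C[C@H]([C@H]3C)C4(C)C)[C@@H]5C[C@@H]6C[C@H]([C@H]5C)C6(C)C)C1=C(C)CC[C@@]1(O[Si](CC)(CC)CC)C(C)C | intermediate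
7 | (S)-1-[(R)-5-isopropyl-2-methyl-5-(triethylsilyloxy)cyclopent-1-en-1-yl]but-3-en-1-ol | C=CC[C@H](O)C1=C(C)CC[C@@]1(O[Si](CC)(CC)CC)C(C)C | intermediate
8 | potassium [(2R,5R)-2-allyl-5-isopropyl-2-methyl-5-(triethylsilyloxy)cyclopentylidene]methanolate | [K+].[O-]C=C1[C@@](C)(CC=C)CC[C@@]1(O[Si](CC)(CC)CC)C(C)C | intermediate
9 | (1R,2R,5R)-2-allyl-5-isopropyl-2-methyl-5-(triethylsilyloxy)cyclopentane-1-carbaldehyde (allyl cis to isopropyl, formyl cis to methyl and silyloxy) | O=C[C@@H]1[C@@](C)(CC=C)CC[C@@]1(O[Si](CC)(CC)CC)C(C)C | intermediate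
10 | diisopinocampheylborinate ester of 11 | C=C(C)C[C@H](OB([C@@H]3C[C@@H]4C[C@H]([C@H]3C)C4(C)C)[C@@H]5C[C@@H]6C[C@H]([C@H]5C)C6(C)C)[C@@H]1[C@@](C)(CC=C)CC[C@@]1(O[Si](CC)(CC)CC)C(C)C | intermediate
11 | (S)-1-[(1S,2R,5R)-2-allyl-5-isopropyl-2-methyl-5-(triethylsilyloxy)cyclopentyl]-3-methylbut-3-en-1-ol | C=C(C)C[C@H](O)[C@@H]1[C@@](C)(CC=C)CC[C@@]1(O[Si](CC)(CC)CC)C(C)C | intermediate
12 | vanillic acid (4-hydroxy-3-methoxybenzoic acid) | COc1cc(C(=O)O)ccc1O | starting material
13 | tert-butyldimethylsilyl 4-(tert-butyldimethylsilyloxy)-3-methoxybenzoate | COc1cc(C(=O)O[Si](C)(C)C(C)(C)C)ccc1O[Si](C)(C)C(C)(C)C | intermediate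
14 | 4-(tert-butyldimethylsilyloxy)-3-methoxybenzoic acid | COc1cc(C(=O)O)ccc1O[Si](C)(C)C(C)(C)C | intermediate
15 | (S)-1-[(1S,2R,5R)-2-allyl-5-isopropyl-2-methyl-5-(triethylsilyloxy)cyclopentyl]-3-methylbut-3-en-1-yl 4-(tert-butyldimethylsilyloxy)-3-methoxybenzoate | COc1cc(C(=O)O[C@@H](CC(C)=C)[C@@H]2[C@@](C)(CC=C)CC[C@@]2(O[Si](CC)(CC)CC)C(C)C)ccc1O[Si](C)(C)C(C)(C)C | intermediate
16 | (S)-1-[(1S,2R,5R)-2-allyl-5-hydroxy-5-isopropyl-2-methylcyclopentyl]-3-methylbut-3-en-1-yl 4-hydroxy-3-methoxybenzoate | COc1cc(C(=O)O[C@@H](CC(C)=C)[C@@H]2[C@@](C)(CC=C)CC[C@@]2(O)C(C)C)ccc1O | intermediate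
17 | teferin, (1R,4R,5S,6S)-4-hydroxydauc-8-en-6-yl 4-hydroxy-3-methoxybenzoate | COc1cc(C(=O)O[C@H]2CC(C)=CC[C@@]3(C)CC[C@@](O)(C(C)C)[C@H]23)ccc1O | target

**Step count and risks**

Total steps: 10. Longest linear sequence: 9 (steps 1 to 6 and 8 to 10); step 7 is a one-step side branch.

Most likely to fail, in this order:

- **Step 5 (anionic oxy-Cope).** The alkoxide may fragment to allylpotassium and enal 5 and recombine without stereocontrol. Enolate 8 may expel its β-silyloxy group. The allyl group has to travel across the isopropyl face, so part of the material may react through the rotamer with the alkoxide oxygen eclipsing the C1 methyl group, which would give the C1 epimer. The fallback leaves the anionic manifold. Setting out from 7, the carbinol would be silylated (TMSCl, imidazole, DMF) to (S)-trimethyl{1-[(R)-5-isopropyl-2-methyl-5-(triethylsilyloxy)cyclopent-1-en-1-yl]but-3-en-1-yloxy}silane F1. F1 would be heated in o-dichlorobenzene at 200 to 220 °C in a sealed tube, so that the neutral siloxy-Cope shift gives {[(2R,5R)-2-allyl-5-isopropyl-2-methyl-5-(triethylsilyloxy)cyclopentylidene]methoxy}trimethylsilane F2 with no enolate and no alkoxide present. Cold dilute acid (1 M HCl, THF, 0 °C) would hydrolyse F2, and amine equilibration at C5 would bring the route back to 9.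

- **Step 3 (aldol condensation).** The aldehyde enamine may lose the β-silyloxy group before it cyclises, or the aldol may eliminate toward C4 instead of C1; either path destroys the bought stereocentre. The fallback separates ring closure from elimination. Setting out from 4, the aldol addition would be stopped at the ketol stage (L-proline, DMSO, 0 to 25 °C) to give (5R)-2-hydroxy-5-isopropyl-2-methyl-5-(triethylsilyloxy)cyclopentane-1-carbaldehyde F3 as a mixture at the two new centres. Burgess reagent (PhMe, 50 °C) would then activate only the free tertiary hydroxyl on C1 and eliminate it toward the formyl-bearing carbon, returning to 5.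

- **Step 6 (methallylboration).** Addition of the bulky borane to an aldehyde flanked by two quaternary carbons may be slow, and the facial preference of the substrate may oppose the reagent, so that C6 selectivity erodes. The fallback sets C6 by reduction instead of addition. Setting out from 9, 2-methylallylmagnesium chloride (THF, −78 °C) would give 1-[(1S,2R,5R)-2-allyl-5-isopropyl-2-methyl-5-(triethylsilyloxy)cyclopentyl]-3-methylbut-3-en-1-ol F4 as a mixture at C6. Dess–Martin periodinane (NaHCO3, CH2Cl2, 0 °C) would give 1-[(1R,2R,5R)-2-allyl-5-isopropyl-2-methyl-5-(triethylsilyloxy)cyclopentyl]-3-methylbut-3-en-1-one F5. Reduction with (R)-2-methyl-CBS-oxazaborolidine and catecholborane (PhMe, −78 °C) should deliver hydride to the re face, between the large cyclopentyl and the small methallyl flank, and return to 11 as the 6S alcohol; catecholborane is chosen so that the two alkenes are not hydroborated.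

**Further compounds**

F1 | step 5 | (S)-trimethyl{1-[(R)-5-isopropyl-2-methyl-5-(triethylsilyloxy)cyclopent-1-en-1-yl]but-3-en-1-yloxy}silane | C=CC[C@H](O[Si](C)(C)C)C1=C(C)CC[C@@]1(O[Si](CC)(CC)CC)C(C)C
F2 | step 5 | {[(2R,5R)-2-allyl-5-isopropyl-2-methyl-5-(triethylsilyloxy)cyclopentylidene]methoxy}trimethylsilane | C[Si](C)(C)OC=C1[C@@](C)(CC=C)CC[C@@]1(O[Si](CC)(CC)CC)C(C)C
F3 | step 3 | (5R)-2-hydroxy-5-isopropyl-2-methyl-5-(triethylsilyloxy)cyclopentane-1-carbaldehyde (mixture at C1 and C2) | O=CC1C(C)(O)CC[C@@]1(O[Si](CC)(CC)CC)C(C)C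
F4 | step 6 | 1-[(1S,2R,5R)-2-allyl-5-isopropyl-2-methyl-5-(triethylsilyloxy)cyclopentyl]-3-methylbut-3-en-1-ol (mixture at the carbinol carbon) | C=C(C)CC(O)[C@@H]1[C@@](C)(CC=C)CC[C@@]1(O[Si](CC)(CC)CC)C(C)C
F5 | step 6 | 1-[(1R,2R,5R)-2-allyl-5-isopropyl-2-methyl-5-(triethylsilyloxy)cyclopentyl]-3-methylbut-3-en-1-one | C=C(C)CC(=O)[C@@H]1[C@@](C)(CC=C)CC[C@@]1(O[Si](CC)(CC)CC)C(C)C
A1 | direct plan | 3,6-dimethylcyclohepta-2,5-dien-1-one | O=C1C=C(C)CC=C(C)C1
A2 | direct plan | 1-isopropylcyclopropan-1-ol | CC(C)C1(O)CC1
A3 | direct plan | (1R,4R,5R)-4-hydroxydauc-8-en-6-one | O=C1CC(C)=CC[C@@]2(C)CC[C@@](O)(C(C)C)[C@H]12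
A4 | direct plan | jaeschkeanadiol, (1R,4R,5S,6S)-dauc-8-ene-4,6-diol | O[C@H]1CC(C)=CC[C@@]2(C)CC[C@@](O)(C(C)C)[C@H]12
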